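After 3.0 min at 40 °C, how much J can stand in a flask charged with 19 mM of Q?

| flask | Z | Q | temperature | remark | time |
|---|---|---|---|---|---|
| epsilon | 0.80 M | 9.5 mM | 40 °C | run made earlier |  |
| Saturday's | 0.80 M | 19 mM |  | at 25 °C until 50 s, from then on at 40 °C | 3.0 min |
| Thursday's | 0.80 M | 19 mM | 40 °C |  | 3.0 min |
| Monday's | 0.80 M | 19 mM | 25 °C |  | 3.0 min |

- epsilon (time / s: J / %, L / %): 10.0: 10, 1; 12.0: 11, 0; 25.0: 28, 2; 40.0: 35, 0

(each reading ± 2 percentage points)

- the earlier runs do not show what temperature does; that part of a forecast is a guess
- no earlier run changes the charge of Q; that part of a forecast is a guess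
- a reading or a percentage of L counts all its forms, free or not

- which flask leads in amount of J, in percent of the Z charged ("all alike" within 1.5 percentage points) (Saturday's / Thursday's / Monday's / all alike)
- how much J is there at the end, in percent of the Z charged: Saturday's
- how much J is there at the end, in percent of the Z charged: Thursday's
- how much J is there at the end, in percent of the Z charged: Monday's

*How fast does Z go?* In the epsilon run at 40.0 s, J reads 35% and L reads 0%. Read as a first-order loss of Z, that gives a constant of 0.646 min⁻¹, with the scatter of those readings in it.

*And J, when L hardly shows?* L's highest reading is 2%, against a scatter of 2 percentage points, so I let that much stand at 40.0 s. J averaged about half its last reading over that time, which gives a rough figure of 0.171 min⁻¹ for its loss constant. That is an estimate from a reading within the scatter, not a measurement.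

*At 19 mM of Q?* No run shows this, so I guess. I let J's loss follow Q and leave Z's loss unchanged, which gives 0.343 min⁻¹.

*What rule follows?* In this reckoning, with temperature and Q held, J is made in proportion to Z and used in proportion to J, so it stops rising when J over Z equals the ratio of the two constants. At this temperature and charge that ratio is 1.88, and I call it the crest ratio, a selectivity factor for making against using J.

*Does Thursday's flask pass its crest?* The two first-order steps give my own figure of 45.5% of J at the end. J over Z is then 3.16, above the crest ratio, so by this reckoning Thursday's has passed it. No run shows what temperature does, so it is a guess that Saturday's, at 25 °C until 50 s, ends nearer its crest than Thursday's and leads, with Monday's last.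

*And the forecast?* It names Saturday's, with 86%, 85% and 71% for Saturday's, Thursday's and Monday's, and states: “I assume rate is proportional to Q”. Its Thursday's figure stands above mine.

The flasks give 51.8% for Saturday's, 48.5% for Thursday's and 31.6% for Monday's, so Saturday's leads, at a figure below its forecast. In Saturday's, J made over J used, each step taken net, is 3.83 at 1.37 min and 0.809 at 3.00 min. Saturday's ends with J over Z at 2.87, above the crest ratio of 1.88, so the rule puts it past its crest.

    Z → J (k = 0.160 min⁻¹, Ea = 78.0 kJ mol⁻¹)
    Q + J → Q + L (k = 6.00 M⁻¹ min⁻¹, Ea = 52.0 kJ mol⁻¹)
    Z + L ⇌ D, settled at all times (K = 0.620 M⁻¹, ΔH = −61.0 kJ mol⁻¹)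
    (constants at 25 °C)

Take a neighbour of Saturday's charged with 0.0076 M of Q. If J's loss follows Q as I guessed, the crest ratio at 40 °C becomes 4.71, and with Z at Saturday's 18.1% the crest needs 85.3% of J, more than the 81.9% that has left Z. So by this reckoning J in the neighbour should still be rising at the end. The neighbour gives 67.8% of J with 18.2% of Z, a ratio of 3.73, below its crest ratio.

The numbers in the tables were computed for substances that don't exist; noise was put on by code.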